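1. Late in the dusk run, at 2.50 min, starting material was down to 6.5 % of the charge, yet target stood at 1.4 %, so hardly any of what had been consumed had appeared as target.

all flasks: starting material 0.50 M (fed, over 8.0 s)

| run | free catalyst | remark | time |
|---|---|---|---|
| dusk | 0.13 mol% | run made earlier; the fed solution adds 0.25 times the starting volume |  |
| dawn | 13 mol% | run made earlier; the fed solution adds 0.25 times the starting volume |  |
| Sunday's | 0.2 mol% | the fed solution adds 0.25 times the starting volume | 2.5 min |
| Monday's | 0.6 mol% | the fed solution adds 0.25 times the starting volume | 2.5 min |
| Wednesday's | 1.5 mol% | the fed solution adds 0.25 times the starting volume | 2.5 min |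
| Thursday's | 5 mol% | the fed solution adds 0.25 times the starting volume | 2.5 min |
| Friday's | 15 mol% | the fed solution adds 0.25 times the starting volume | 2.5 min |

| run | time / min | target / % | starting material / % |
|---|---|---|---|
| dusk | 0.417 | 0.3 | 33.2 |
| dusk | 0.833 | 0.4 | 17.5 |
| dusk | 1.33 | 1.4 | 11.7 |
| dusk | 1.50 | 0.2 | 9.4 |
| dusk | 2.00 | 1.3 | 6.8 |
| dusk | 2.50 | 1.4 | 6.5 |
| dawn | 0.167 | 15.7 | 52.7 |
| dawn | 0.500 | 42.7 | 8.5 |
| dawn | 0.833 | 39.1 | 0.7 |
| dawn | 1.33 | 23.7 | 0 |
| dawn | 2.00 | 14.6 | 0 |
| dawn | 2.50 | 11.6 | 0 |

(readings scatter by 0.5 percentage points)

- charges are per starting volume, the dose included; the dosed solution carries all of it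
- "hardly changes" means that all values lie within two and a half points (for a concentration: within two and a half percent of the largest)

- amount of target at the end, in percent of the starting material charged for Sunday's, Monday's, Wednesday's, Thursday's, Friday's, in this order
- how the row runs (rises, then falls / hardly changes / falls all the way / falls, then rises / rises all the way)

2. I therefore treated target at low loading as a small correction to a starting-material curve that goes its own way. If that curve stays the same and target is not lost, then at a fixed time target scales with the loading of free catalyst. I called the ratio the yield per loading: target at the end in fractions of the charge, divided by the loading. The last two dusk readings give 10.4. Each carries a scatter of 0.5 percentage points, so this is a rough reading.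

3. The first setting is the dosing time. The feed took 8.0 s, far shorter than the 2.5 min of the run, so by hand I expected a longer or shorter dose to matter little and reckoned as if the charge went in at once.

4. The second setting is the loading. The yield per loading gave 2.08 % for Sunday's, 6.23 % for Monday's and 15.6 % for Wednesday's. For the dawn run it gave 135 %, far above the 11.6 % read at the end, so the correction is no longer small at that loading. In the dawn run, target had also fallen from a reading of 42.7 %. Friday's loading lies close to the dawn run's, so I took 11.6 % for Friday's. My figure for Wednesday's stands above that, so I expected the row to rise and then fall.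

5. The forecast gave 2.2 %, 5.2 %, 9 %, 12 % and 11.7 %, with the shape "rises, then falls", holding that “second-order decay forgets the peak height”.

6. The flasks gave 2.79 %, 7.61 %, 15.0 %, 18.8 % and 11.5 %, and the row ran: rises, then falls.

    starting material + free catalyst → catalyst intermediate (k = 2.60 L mol⁻¹ s⁻¹)
    2 starting material → self-condensation product (k = 0.130 L mol⁻¹ s⁻¹)
    catalyst intermediate → free catalyst + target (k = 0.260 s⁻¹)
    target + free catalyst ⇌ isomer of the product + free catalyst, rate k4*[free catalyst]*[target] forward; the back reaction follows from the equilibrium constant (K = 5.80, k = 0.400 L mol⁻¹ s⁻¹)

The yield per loading had said 2.08 % for Sunday's, which gave 2.79 %, and 6.23 % for Monday's, which gave 7.61 %. The dosing of starting material over time made no difference to Sunday's target. In Sunday's, at 0.227 min, the instantaneous selectivity stood against the catalyst: self-condensation used starting material 88 times as fast as the step into catalyst intermediate.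

Readings and results were computed with made-up constants; scatter was added.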